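**Plan**

1. Numbering: ring A (five-membered) is C1 (quaternary, CH3), C2 (CHOH), C3, C4 (isopropyl carbinol), C5 (fusion CH); ring B (seven-membered) runs C5, C6 (O-angelate), C7, C8 (CH3, epoxide), C9 (epoxide CH), C10 (O-angelate), C1. The α face carries the C1 methyl and H5 and is the convex face of the cis-fused bicycle.
2. Enabling feature: the two oxygenated ring B carbons C6 and C10 sit on the two atoms of the C1–C5 fusion bond, and C7–C8(CH3)–C9 between them is an isobutene unit. Ring B is therefore a cis-1,2-dialdehyde on ring A joined to a 2-methylenepropane-1,3-diyl dianion.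
3. Cuts, in order: both angelate acyl–O bonds; the epoxide back to a C8=C9 alkene beside a C10 carbinol; that alkene back to an exocyclic methylene with C6 and C10 as carbinols; then C6–C7 and C9–C10 together; the dialdehyde back to a cyclobutene, and the cyclobutene to a cyclopentenone plus acetylene.
4. Forward: ring A is the starting cyclopentenone. A cyclobutene is fused on by [2+2] photocycloaddition and serves only as a masked cis-dialdehyde. Ring B is then closed in one operation with 3-chloro-2-(chloromethyl)prop-1-ene.
5. Stereochemistry: C2 from the (S)-silyloxy enone; C1 and C5 from cycloaddition anti to that silyloxy group; C4 from convex-face organocerium addition; C6 from hydride delivered by the C4 hydroxyl; C10 from convex-face Luche reduction; C8 and C9 from epoxidation directed by the C10 hydroxyl; the ester geometry from angelic acid.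

Key step: step 7

Remark: 1 is assumed to be purchased enantiopure in the (S) form; ring-chain tautomers (lactol or hemiketal forms) of 11, 12, 15 and 16 are drawn open-chain.

Abbreviations: TBS = tert-butyldimethylsilyl, TES = triethylsilyl.

**Route**

Step 1
Reactants: 1 (S)-4-(tert-butyldimethylsilyloxy)cyclopent-2-en-1-one
Product: 2 (3S,4S)-4-(tert-butyldimethylsilyloxy)-3-methyl-1-(trimethylsilyloxy)cyclopent-1-ene
Conditions: Me2CuLi (from MeLi and CuI), TMSCl, Et3N, THF/Et2O, −78 °C; crude product used directly
Reagents that add atoms: lithium dimethylcuprate, [Li+].C[Cu-]C; chlorotrimethylsilane, C[Si](C)(C)Cl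
Why: Conjugate addition of a Gilman cuprate anti to the C4 silyloxy group, with chlorotrimethylsilane trapping the regiodefined enolate on oxygen before it can equilibrate and expel the silyloxy group; the new C3 centre (methyl trans to the silyloxy group) is removed again in step 2.

Step 2
Reactants: 2 (3S,4S)-4-(tert-butyldimethylsilyloxy)-3-methyl-1-(trimethylsilyloxy)cyclopent-1-ene
Product: 3 (S)-4-(tert-butyldimethylsilyloxy)-3-methylcyclopent-2-en-1-one
Conditions: Pd(OAc)2 (cat.), O2 (1 atm), DMSO, rt
Reagents that add atoms: none
Why: Saegusa–Ito oxidation, in which the silyl enol ether is transferred to divalent palladium, β-hydride elimination of H3 places the double bond at C2=C3 beside the new methyl group, and O2 returns zerovalent palladium to the divalent state, the C4 stereocentre staying untouched.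

Step 3
Reactants: 3 (S)-4-(tert-butyldimethylsilyloxy)-3-methylcyclopent-2-en-1-one; 4 acetylene
Product: 5 (1R,4S,5S)-4-(tert-butyldimethylsilyloxy)-5-methylbicyclo[3.2.0]hept-6-en-2-one
Conditions: hν (medium-pressure Hg lamp, Pyrex filter), acetone saturated with acetylene, −78 °C, stopped at partial conversion
Reagents that add atoms: none
Why: Enone–alkyne [2+2] photocycloaddition through the enone triplet gives the necessarily cis-fused cyclobutene, and acetylene should bond to the methyl-bearing β-carbon on the face opposite the adjacent silyloxy group, which sets the quaternary carbon and the fusion CH (future C1 and C5) relative to the silyl ether.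

Step 4
Reactants: 5 (1R,4S,5S)-4-(tert-butyldimethylsilyloxy)-5-methylbicyclo[3.2.0]hept-6-en-2-one
Product: 6 (1R,2R,4S,5S)-4-(tert-butyldimethylsilyloxy)-5-methyl-2-(propan-2-yl)bicyclo[3.2.0]hept-6-en-2-ol
Conditions: i-PrMgCl, CeCl3 (anhydrous), THF, −78 °C
Reagents that add atoms: isopropylmagnesium chloride, CC(C)[Mg]Cl
Why: CeCl3-mediated Grignard (organocerium) 1,2-addition, whose low basicity should avoid enolisation and β-elimination of the silyloxy group, and which should attack the convex face of the bicyclo[3.2.0]heptenone anti to the cyclobutene, placing isopropyl exo and the hydroxyl endo (future 4α-isopropyl, 4β-OH).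

Step 5
Reactants: 6 (1R,2R,4S,5S)-4-(tert-butyldimethylsilyloxy)-5-methyl-2-(propan-2-yl)bicyclo[3.2.0]hept-6-en-2-ol
Product: 7 (1R,2R,4S,5S)-4-(tert-butyldimethylsilyloxy)-5-methyl-2-(propan-2-yl)-2-(triethylsilyloxy)bicyclo[3.2.0]hept-6-ene
Conditions: TESOTf, 2,6-lutidine, CH2Cl2, −78 to 0 °C
Reagents that add atoms: triethylsilyl trifluoromethanesulfonate, CC[Si](CC)(CC)OS(=O)(=O)C(F)(F)F
Why: Silyl triflate silylation of a hindered tertiary alcohol, which keeps the C4 oxygen from forming a lactol with, or undergoing retro-aldol loss of, the formyl groups generated in the next step.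

Step 6
Reactants: 7 (1R,2R,4S,5S)-4-(tert-butyldimethylsilyloxy)-5-methyl-2-(propan-2-yl)-2-(triethylsilyloxy)bicyclo[3.2.0]hept-6-ene
Product: 9 (1S,2R,3R,5S)-5-(tert-butyldimethylsilyloxy)-1-methyl-3-(propan-2-yl)-3-(triethylsilyloxy)cyclopentane-1,2-dicarbaldehyde, via ozonide 8 (not isolated)
Conditions: O3, CH2Cl2, −78 °C; then PPh3, −78 °C to rt; crude dialdehyde used at once
Reagents that add atoms: ozone, [O-][O+]=O
Why: Ozonolysis with reductive work-up, in which the strained cyclobutene is the only alkene and its ozonide is reduced by PPh3 under neutral conditions to the cis-1,2-dialdehyde (formyl carbons = future C10 on C1 and C6 on C5) without epimerising the formyl-bearing C5.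

Step 7
Reactants: 9 (1S,2R,3R,5S)-5-(tert-butyldimethylsilyloxy)-1-methyl-3-(propan-2-yl)-3-(triethylsilyloxy)cyclopentane-1,2-dicarbaldehyde; 10 3-chloro-2-(chloromethyl)prop-1-ene
Product: 13 cis-fused 8-methylene hydroazulene-6,10-diol carrying 2α-OTBS and 4β-OTES (epimer mixture at C6 and C10), via C6 mono-adduct 11 (not isolated), via C10 mono-adduct 12 (not isolated)
Conditions: In powder, NaI (cat.), THF/H2O (1:1), rt, slow addition of 9 and 10, high dilution
Reagents that add atoms: none
Why: Iodide-assisted insertion of indium metal into one C–Cl bond of 10 gives a 2-(chloromethyl)allylindium that adds to either formyl group of 9 through a cyclic six-membered chair-like transition state with allyl transposition (C6–C7 or C9–C10, mono-adducts 11 and 12), after which insertion into the remaining allylic C–Cl bond gives a tethered allylindium that adds to the neighbouring aldehyde and forms the second bond. The closest known chemistry is the indium-mediated Barbier allylation of aldehydes in aqueous media together with the use of 2-methylenepropane-1,3-diyl dihalides as trimethylenemethane dianion equivalents in double allylations and annulations of dicarbonyl compounds. Ring B closes in a 7-exo-trig mode, the attacked C=O lying outside the new seven-membered ring, and the exocyclic methylene ends up on C8. The new carbinol centres C6 and C10 are governed only by 1,2-induction from the adjacent ring A stereocentres C5 and C1, and no selectivity is required because both are oxidised in step 9. What the step needs is intramolecular capture of the second aldehyde in preference to oligomerisation and to protonolysis of the allylindium: the cis-1,2 arrangement on the cyclopentane holds that aldehyde (free or as its reversibly formed five-membered lactol, a form that allylindium reagents are known to engage in water) within reach of the tethered nucleophile, and slow addition at high dilution keeps intermolecular addition down. Both orders of attack converge on one constitution, and the silyl ethers and the epimerisable C5–H tolerate the near-neutral aqueous medium.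

Step 8
Reactants: 13 cis-fused 8-methylene hydroazulene-6,10-diol carrying 2α-OTBS and 4β-OTES
Product: 14 2α-(tert-butyldimethylsilyloxy)-8-methylene hydroazulene-4β,6,10-triol
Conditions: HF·pyridine, pyridine, THF, 0 °C
Reagents that add atoms: none
Why: Selective fluoride-mediated desilylation, the triethylsilyl ether being cleaved far faster than the tert-butyldimethylsilyl ether, which is additionally shielded by the neighbouring quaternary C1, so that only the C4 hydroxyl is freed.

Step 9
Reactants: 14 2α-(tert-butyldimethylsilyloxy)-8-methylene hydroazulene-4β,6,10-triol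
Product: 15 2α-(tert-butyldimethylsilyloxy)-4β-hydroxy-8-methylene hydroazulene-6,10-dione
Conditions: Dess–Martin periodinane, NaHCO3, CH2Cl2, 0 °C to rt; filtered through a short neutral pad and used directly
Reagents that add atoms: none
Why: Dess–Martin oxidation turns both secondary carbinols into ketones and so erases the unselective C6 and C10 configurations, leaves the tertiary C4 hydroxyl alone, and under bicarbonate buffering should spare C5 (now α to the C6 carbonyl) from epimerisation, while any drift of the exocyclic alkene into conjugation would not be fatal because all alkene isomers converge in step 11.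

Step 10
Reactants: 15 2α-(tert-butyldimethylsilyloxy)-4β-hydroxy-8-methylene hydroazulene-6,10-dione
Product: 16 2α-(tert-butyldimethylsilyloxy)-4β,6α-dihydroxy-8-methylene hydroazulen-10-one
Conditions: Me4NBH(OAc)3, MeCN/AcOH (1:1), −30 °C
Reagents that add atoms: none
Why: Evans–Saksena directed reduction, in which the reagent exchanges an acetate for the C4 hydroxyl and delivers hydride through a six-membered transition state to the β-positioned C6 carbonyl only (C10 is γ to that hydroxyl and the reagent does not reduce ketones intermolecularly), the hydride arriving on the C4-facing β side of C6 so that the new hydroxyl is α, cis to H5.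

Step 11
Reactants: 16 2α-(tert-butyldimethylsilyloxy)-4β,6α-dihydroxy-8-methylene hydroazulen-10-one
Product: 17 2α-(tert-butyldimethylsilyloxy)-4β,6α-dihydroxy-8-methyl hydroazul-8-en-10-one (C8=C9 enone)
Conditions: DBU, CH2Cl2, rt
Reagents that add atoms: none
Why: Base-mediated isomerisation of a β,γ- to an α,β-unsaturated ketone through the C10 dienolate, C10 being the only carbonyl left, so that reprotonation at the exocyclic carbon moves the alkene to C8=C9 and turns the methylene into the C8 methyl while C5 is no longer α to a carbonyl and cannot epimerise.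

Step 12
Reactants: 17 2α-(tert-butyldimethylsilyloxy)-4β,6α-dihydroxy-8-methyl hydroazul-8-en-10-one
Product: 18 2α-(tert-butyldimethylsilyloxy)-8-methyl hydroazul-8-ene-4β,6α,10β-triol
Conditions: NaBH4, CeCl3·7H2O, MeOH, −78 °C
Reagents that add atoms: none
Why: Luche 1,2-reduction of the cerium-activated enone, in which hydride should approach C10 from the convex α face (the side of the angular methyl and H5, away from ring A folded under the concave face) and so give the 10β allylic alcohol.

Step 13
Reactants: 18 2α-(tert-butyldimethylsilyloxy)-8-methyl hydroazul-8-ene-4β,6α,10β-triol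
Product: 19 2α-(tert-butyldimethylsilyloxy)-8β,9β-epoxy-8α-methyl hydroazulene-4β,6α,10β-triol
Conditions: VO(acac)2 (cat.), t-BuOOH, CH2Cl2, 0 °C to rt
Reagents that add atoms: tert-butyl hydroperoxide, CC(C)(C)OO
Why: Hydroxyl-directed vanadium-catalysed epoxidation, in which the vanadate ester of the allylic C10 hydroxyl delivers oxygen to the same β face of the trisubstituted C8=C9 alkene and thereby sets C8 and C9, the homoallylic C6 hydroxyl on the opposite face directing much more slowly.

Step 14
Reactants: 19 2α-(tert-butyldimethylsilyloxy)-8β,9β-epoxy-8α-methyl hydroazulene-4β,6α,10β-triol; 20 angelic acid ((Z)-2-methylbut-2-enoic acid)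
Product: 22 6α,10β-bis(angelate) of 19 (2α-OTBS and 4β-OH retained), via angelic 2,4,6-trichlorobenzoic anhydride 21 (not isolated)
Conditions: 20 (excess, at least two equivalents per 19), 2,4,6-trichlorobenzoyl chloride (matching amount), Et3N, toluene, rt; then 19, toluene, 80 °C
Reagents that add atoms: angelic acid (second equivalent, which supplies the second angeloyl group), C/C=C(/C)C(=O)O
Why: Yamaguchi-type esterification through the mixed anhydride, run without a nucleophilic catalyst so that the (Z)-2-methylbut-2-enoyl group is not isomerised to the tiglate, in which two equivalents of the anhydride (and hence of angelic acid) are consumed, one by each secondary hydroxyl, while the tertiary C4 hydroxyl is too hindered to react.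

Step 15
Reactants: 22 6α,10β-bis(angelate) of 19
Product: 23 CNP0265715.3 (target)
Conditions: TBAF, AcOH (1:1), THF, 0 °C to rt
Reagents that add atoms: none
Why: Fluoride-mediated desilylation buffered with acetic acid, which removes the last silyl ether without leaving a free alkoxide and should therefore avoid acyl migration from O10 to O2 and acid- or base-induced opening of the epoxide.

**Compound list**

1 | (S)-4-(tert-butyldimethylsilyloxy)cyclopent-2-en-1-one | O=C1C=C[C@@H](O[Si](C)(C)C(C)(C)C)C1 | starting material
2 | (3S,4S)-4-(tert-butyldimethylsilyloxy)-3-methyl-1-(trimethylsilyloxy)cyclopent-1-ene | C[C@H]1C=C(O[Si](C)(C)C)C[C@@H]1O[Si](C)(C)C(C)(C)C | intermediate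
3 | (S)-4-(tert-butyldimethylsilyloxy)-3-methylcyclopent-2-en-1-one | CC1=CC(=O)C[C@@H]1O[Si](C)(C)C(C)(C)C | intermediate
4 | acetylene | C#C | starting material
5 | (1R,4S,5S)-4-(tert-butyldimethylsilyloxy)-5-methylbicyclo[3.2.0]hept-6-en-2-one (silyloxy group exo, anti to the cyclobutene) | C1=C[C@@]2(C)[C@@H]1C(=O)C[C@@H]2O[Si](C)(C)C(C)(C)C | intermediate
6 | (1R,2R,4S,5S)-4-(tert-butyldimethylsilyloxy)-5-methyl-2-(propan-2-yl)bicyclo[3.2.0]hept-6-en-2-ol (isopropyl exo, hydroxyl endo) | C1=C[C@@]2(C)[C@@H]1[C@](O)(C(C)C)C[C@@H]2O[Si](C)(C)C(C)(C)C | intermediate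
7 | (1R,2R,4S,5S)-4-(tert-butyldimethylsilyloxy)-5-methyl-2-(propan-2-yl)-2-(triethylsilyloxy)bicyclo[3.2.0]hept-6-ene | C1=C[C@@]2(C)[C@@H]1[C@](O[Si](CC)(CC)CC)(C(C)C)C[C@@H]2O[Si](C)(C)C(C)(C)C | intermediate
8 | ozonide of 7 (2,3,7-trioxabicyclo[2.2.1]heptane fused to ring A across C1–C5; either bridge orientation) | C[C@@]12[C@@H](C3OOC1O3)[C@](O[Si](CC)(CC)CC)(C(C)C)C[C@@H]2O[Si](C)(C)C(C)(C)C | intermediate (not isolated)
9 | (1S,2R,3R,5S)-5-(tert-butyldimethylsilyloxy)-1-methyl-3-(propan-2-yl)-3-(triethylsilyloxy)cyclopentane-1,2-dicarbaldehyde (cis-dialdehyde) | O=C[C@@]1(C)[C@@H](C=O)[C@](O[Si](CC)(CC)CC)(C(C)C)C[C@@H]1O[Si](C)(C)C(C)(C)C | intermediate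
10 | 3-chloro-2-(chloromethyl)prop-1-ene | C=C(CCl)CCl | starting material
11 | C6 mono-adduct: 9 with the C6 formyl group converted into a 3-(chloromethyl)-1-hydroxybut-3-enyl group, C10 formyl group intact (carbinol epimers) | O=C[C@@]1(C)[C@@H](C(O)CC(=C)CCl)[C@](O[Si](CC)(CC)CC)(C(C)C)C[C@@H]1O[Si](C)(C)C(C)(C)C | intermediate (not isolated)
12 | C10 mono-adduct: 9 with the C10 formyl group converted into a 3-(chloromethyl)-1-hydroxybut-3-enyl group, C6 formyl group intact (carbinol epimers) | ClCC(=C)CC(O)[C@@]1(C)[C@@H](C=O)[C@](O[Si](CC)(CC)CC)(C(C)C)C[C@@H]1O[Si](C)(C)C(C)(C)C | intermediate (not isolated)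
13 | cis-fused hydroazulene-6,10-diol with exocyclic methylene on C8: 1α-methyl, 5α-H, 2α-OTBS, 4β-OTES, 4α-isopropyl (C6 and C10 configurations left open, epimer mixture) | OC1CC(=C)CC(O)[C@@]2(C)[C@@H]1[C@](O[Si](CC)(CC)CC)(C(C)C)C[C@@H]2O[Si](C)(C)C(C)(C)C | intermediate
14 | 13 with free 4β-hydroxyl: 2α-OTBS-8-methylene hydroazulene-4β,6,10-triol (C6/C10 epimer mixture) | OC1CC(=C)CC(O)[C@@]2(C)[C@@H]1[C@](O)(C(C)C)C[C@@H]2O[Si](C)(C)C(C)(C)C | intermediate
15 | 2α-OTBS-4β-hydroxy-4α-isopropyl-1α-methyl-8-methylene-cis-hydroazulene-6,10-dione | O=C1CC(=C)CC(=O)[C@@]2(C)[C@@H]1[C@](O)(C(C)C)C[C@@H]2O[Si](C)(C)C(C)(C)C | intermediate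
16 | 2α-OTBS-4β,6α-dihydroxy-4α-isopropyl-1α-methyl-8-methylene-cis-hydroazulen-10-one | O[C@H]1CC(=C)CC(=O)[C@@]2(C)[C@@H]1[C@](O)(C(C)C)C[C@@H]2O[Si](C)(C)C(C)(C)C | intermediate
17 | 2α-OTBS-4β,6α-dihydroxy-4α-isopropyl-1α,8-dimethyl-cis-hydroazul-8-en-10-one (C8=C9 enone) | O[C@H]1CC(C)=CC(=O)[C@@]2(C)[C@@H]1[C@](O)(C(C)C)C[C@@H]2O[Si](C)(C)C(C)(C)C | intermediate
18 | 2α-OTBS-4α-isopropyl-1α,8-dimethyl-cis-hydroazul-8-ene-4β,6α,10β-triol | O[C@H]1CC(C)=C[C@H](O)[C@@]2(C)[C@@H]1[C@](O)(C(C)C)C[C@@H]2O[Si](C)(C)C(C)(C)C | intermediate
19 | 2α-OTBS-8β,9β-epoxy-4α-isopropyl-1α,8α-dimethyl-cis-hydroazulene-4β,6α,10β-triol | O[C@H]1C[C@]2(C)O[C@@H]2[C@H](O)[C@@]2(C)[C@@H]1[C@](O)(C(C)C)C[C@@H]2O[Si](C)(C)C(C)(C)C | intermediate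
20 | angelic acid, (Z)-2-methylbut-2-enoic acid | C/C=C(/C)C(=O)O | starting material
21 | angelic 2,4,6-trichlorobenzoic anhydride | C/C=C(/C)C(=O)OC(=O)c1c(Cl)cc(Cl)cc1Cl | intermediate (not isolated)
22 | 6α,10β-bis[(Z)-2-methylbut-2-enoyloxy]-2α-OTBS-8β,9β-epoxy-4β-hydroxy-4α-isopropyl-1α,8α-dimethyl-cis-hydroazulene | C/C=C(/C)C(=O)O[C@H]1C[C@]2(C)O[C@@H]2[C@H](OC(=O)/C(C)=C\C)[C@@]2(C)[C@@H]1[C@](O)(C(C)C)C[C@@H]2O[Si](C)(C)C(C)(C)C | intermediate
23 | CNP0265715.3: (1S,2S,4R,5S,6S,8S,9R,10R) in the numbering above; 6α,10β-bis(angeloyloxy)-8β,9β-epoxy-2α,4β-dihydroxy-4α-isopropyl-1α,8α-dimethyl-cis-hydroazulene (5α-H) | C/C=C(/C)C(=O)O[C@H]1C[C@]2(C)O[C@@H]2[C@H](OC(=O)/C(C)=C\C)[C@@]2(C)[C@@H]1[C@](O)(C(C)C)C[C@@H]2O | target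

**Step count**

Total: 15 steps. Longest linear sequence: 15 steps (1 to 23); acetylene, 10 and angelic acid enter directly.

**Steps most likely to fail**

Step 7 (ring B closure). After the first addition the carbinol may close onto the neighbouring formyl group as a five-membered lactol while the tethered C–Cl bond is metalated only slowly. The allylindium that does form can then be protonated by water or add to a second molecule, so that methallyl carbinols or oligomers take the place of ring B. The fallback sets out from 9 and 10. Only the first allylation is run (In powder, THF/H2O, 0 °C, no iodide, one equivalent of 10). The mono-adducts are isolated in their ring-closed forms, the C10 lactol of the C6 mono-adduct F1 and the C6 lactol of the C10 mono-adduct F2. Ring B is then closed by an intramolecular Nozaki–Hiyama–Kishi allylation (CrCl2, LiI (cat.), THF/DMF, high dilution, rt). The allylchromium species tolerates the lactol hydroxyl, is not exposed to water, and adds to the aldehyde released from the lactol. The route is rejoined at 13.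

Step 3 (photocycloaddition). The β,γ-unsaturated ketone product absorbs in the same region as the enone and can be lost to a 1,3-acyl shift on continued irradiation. The low concentration of dissolved acetylene slows the cycloaddition, and addition on the silyloxy face may intrude. The fallback sets out from 3. Irradiation with a large excess of (E)-1,2-dichloroethene (Pyrex, CH2Cl2, −20 °C) gives the photostable adduct 4-(tert-butyldimethylsilyloxy)-6,7-dichloro-5-methylbicyclo[3.2.0]heptan-2-one F3 (chloride epimers). CeCl3-mediated addition of i-PrMgCl as in step 4 gives the dichloro carbinol F4. Reductive elimination of the vicinal dichloride with sodium naphthalenide (NaC10H8, THF, −78 °C) restores the cyclobutene. The route is rejoined at 6.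

Step 14 (bis-angeloylation). Acylation of the C10 hydroxyl, flanked by the quaternary C1 and the epoxide, may stall after the C6 hydroxyl has reacted, and prolonged heating may isomerise the angeloyl group to the tigloyl group. The fallback sets out from 19. Both secondary hydroxyls are esterified with the unhindered, non-isomerisable 2-[bis(2,2,2-trifluoroethoxy)phosphoryl]propanoic acid (two equivalents, DCC, DMAP (cat.), CH2Cl2, rt) to give the 6,10-bis(phosphonopropanoate) of 19 F5. A double Still–Gennari olefination with acetaldehyde (KN(SiMe3)2, 18-crown-6, THF, −78 °C) then builds both (Z)-2-methylbut-2-enoates in place. The route is rejoined at 22.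

**Further compounds**

F1 | step 7 | C10 lactol of the C6 mono-adduct 11 (2-oxabicyclo[3.3.0]octan-3-ol form, anomer and carbinol mixture) | OC1OC(CC(=C)CCl)[C@@H]2[C@@]1(C)[C@@H](O[Si](C)(C)C(C)(C)C)C[C@@]2(O[Si](CC)(CC)CC)C(C)C
F2 | step 7 | C6 lactol of the C10 mono-adduct 12 (anomer and carbinol mixture) | OC1OC(CC(=C)CCl)[C@@]2(C)[C@@H]1[C@](O[Si](CC)(CC)CC)(C(C)C)C[C@@H]2O[Si](C)(C)C(C)(C)C
F3 | step 3 | 4-(tert-butyldimethylsilyloxy)-6,7-dichloro-5-methylbicyclo[3.2.0]heptan-2-one (chloride epimers) | ClC1C(Cl)[C@@]2(C)[C@@H]1C(=O)C[C@@H]2O[Si](C)(C)C(C)(C)C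
F4 | step 3 | 4-(tert-butyldimethylsilyloxy)-6,7-dichloro-5-methyl-2-(propan-2-yl)bicyclo[3.2.0]heptan-2-ol (chloride epimers) | ClC1C(Cl)[C@@]2(C)[C@@H]1[C@](O)(C(C)C)C[C@@H]2O[Si](C)(C)C(C)(C)C
F5 | step 14 | 6α,10β-bis{2-[bis(2,2,2-trifluoroethoxy)phosphoryl]propanoate} of 19 | CC(P(=O)(OCC(F)(F)F)OCC(F)(F)F)C(=O)O[C@H]1C[C@]2(C)O[C@@H]2[C@H](OC(=O)C(C)P(=O)(OCC(F)(F)F)OCC(F)(F)F)[C@@]2(C)[C@@H]1[C@](O)(C(C)C)C[C@@H]2O[Si](C)(C)C(C)(C)C
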